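**Retrosynthetic overview**

- Feature: in ring A (the five-membered ring C8–C12) the C9 carbonyl oxygen and the C6 acetoxy oxygen stand 1,4 to each other across the Z exocyclic C7=C8 alkene, and the C12 tertiary hydroxyl sits on the neighbouring ring carbon, on the face that has to take up oxygen. This is the imprint of a diene endoperoxide (3,6-dihydro-1,2-dioxine).
- Target ⇒ C9-keto 5,6-diacetate (C10 chlorine and C10=C11 alkene added last through enol silanes and a selenoxide elimination) ⇒ bicyclic endoperoxide (Kornblum–DeLaMare opening, acetylation).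
- Endoperoxide ⇒ [4+2] addition of singlet oxygen to the C9=C8–C7=C6 diene of a 1-dienylcyclopentenol; this forms C9–O and C6–O.
- Diene ⇒ Stille coupling at C7–C8 of a 2-iodocyclopentenol (from cyclopent-2-en-1-one: α-iodination, asymmetric allylation for C12, oxidative cleavage, Z-Wittig) with an (E)-vinylstannane (from a silyl ynone: asymmetric transfer hydrogenation for C5, hydrostannylation).
- Ring order: the carbocycle is bought; the only ring formed is the dioxine (step 12), and it is opened again in step 13.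

Key step: step 12

Remark: positions are given in prostanoid numbering (C1 ester carbon, C5 and C6 acetoxy carbons, C7 exocyclic alkene carbon, C8–C12 ring, C13–C20 octenyl chain).

Assumption: (S)-BINOL is taken to give the (S)-carbinol 4 in step 2; if the sense of induction proves opposite, (R)-BINOL is used with no other change.

**Route**

Step 1
Reactants: 1 cyclopent-2-en-1-one
Product: 2 2-iodocyclopent-2-en-1-one
Conditions: I2, pyridine, CH2Cl2, 0 °C to rt
Reagents that add atoms: iodine, II
Why: α-Iodination of an enone of the Baylis–Hillman type (Johnson iodination), in which pyridine adds reversibly at the β-carbon, the enolate takes up iodine and loss of pyridine restores the enone.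

Step 2
Reactants: 2 2-iodocyclopent-2-en-1-one; 3 tetraallylstannane
Product: 4 (1S)-2-iodo-1-(prop-2-en-1-yl)cyclopent-2-en-1-ol
Conditions: Ti(OiPr)4 (0.3 equiv), (S)-BINOL (0.3 equiv), iPrOH (20 equiv), CH2Cl2, rt
Reagents that add atoms: none
Why: Catalytic asymmetric 1,2-allylation of a ketone by a titanium BINOLate with tetraallylstannane, in which the flat iodoalkene side and the CH2 side of the carbonyl are told apart so that allyl enters one enantioface and sets the C12 quaternary carbinol as S, without conjugate addition.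

Step 3
Reactants: 4 (1S)-2-iodo-1-(prop-2-en-1-yl)cyclopent-2-en-1-ol
Product: 5 {[(1S)-2-iodo-1-(prop-2-en-1-yl)cyclopent-2-en-1-yl]oxy}trimethylsilane
Conditions: 1-(trimethylsilyl)imidazole, CH2Cl2, rt
Reagents that add atoms: 1-(trimethylsilyl)imidazole, C[Si](C)(C)n1ccnc1
Why: Silylation of the hindered tertiary alcohol under neutral conditions, which masks the hydroxyl so that the β-oxy aldehyde of the next steps cannot undergo retro-aldol cleavage.

Step 4
Reactants: 5 {[(1S)-2-iodo-1-(prop-2-en-1-yl)cyclopent-2-en-1-yl]oxy}trimethylsilane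
Product: 6 [(1S)-2-iodo-1-(trimethylsilyloxy)cyclopent-2-en-1-yl]acetaldehyde
Conditions: K2OsO4·2H2O (2 mol %), NaIO4, 2,6-lutidine, dioxane/H2O 3:1, rt
Reagents that add atoms: sodium periodate, [Na+].[O-]I(=O)(=O)=O (terminal oxidant; its oxygen reaches the aldehyde by way of OsO4)
Why: Lemieux–Johnson oxidative cleavage, in which OsO4 should dihydroxylate the unhindered monosubstituted alkene much faster than the iodine-bearing trisubstituted ring alkene next to the quaternary centre, while the lutidine buffer keeps the silyl ether and the aldehyde intact.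

Step 5
Reactants: 6 [(1S)-2-iodo-1-(trimethylsilyloxy)cyclopent-2-en-1-yl]acetaldehyde; 7 hexyltriphenylphosphonium bromide
Product: 10 (1S)-2-iodo-1-[(2Z)-oct-2-en-1-yl]cyclopent-2-en-1-ol, via hexylidenetriphenylphosphorane 8 (not isolated), via Z-octenyl trimethylsilyl ether 9 (not isolated)
Conditions: 7, NaHMDS, THF, 0 °C; 6, −78 °C to rt; then 1 M HCl, THF, 0 °C
Reagents that add atoms: none
Why: Wittig olefination with a salt-free non-stabilised ylide should give the Z C14=C15 alkene through the kinetically preferred cis-oxaphosphetane, and the tertiary silyl ether is hydrolysed in the brief acidic quench.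

Step 6
Reactants: 11 methyl 5-chloro-5-oxopentanoate; 12 bis(trimethylsilyl)acetylene
Product: 13 methyl 5-oxo-7-(trimethylsilyl)hept-6-ynoate
Conditions: AlCl3, CH2Cl2, 0 °C
Reagents that add atoms: none
Why: Friedel–Crafts-type acylation of an alkynylsilane, in which ipso attack of the acylium ion and loss of Me3SiCl give the silyl ynone while the methyl ester and the second silyl group are untouched.

Step 7
Reactants: 13 methyl 5-oxo-7-(trimethylsilyl)hept-6-ynoate
Product: 14 methyl (5S)-5-hydroxy-7-(trimethylsilyl)hept-6-ynoate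
Conditions: Ru[(S,S)-TsNCH(Ph)CH(Ph)NH](p-cymene) (1 mol %), iPrOH, rt
Reagents that add atoms: none
Why: Noyori asymmetric transfer hydrogenation of an alkynyl ketone, in which the ruthenium hydride and its NH deliver hydride and proton to one carbonyl face with the alkyne in the place an aryl group takes, so that the (S,S)-ligand should set C5 as S.

Step 8
Reactants: 14 methyl (5S)-5-hydroxy-7-(trimethylsilyl)hept-6-ynoate
Product: 15 methyl (5S)-5-hydroxyhept-6-ynoate
Conditions: K2CO3 (0.2 equiv), MeOH, 0 °C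
Reagents that add atoms: none
Why: Base-catalysed methanolysis of the C(sp)–Si bond, which leaves the carbinol centre alone and in methanol keeps the δ-hydroxy methyl ester open.

Step 9
Reactants: 15 methyl (5S)-5-hydroxyhept-6-ynoate
Product: 16 methyl (5S,6E)-5-hydroxy-7-(tributylstannyl)hept-6-enoate
Conditions: Bu3SnH, Pd2(dba)3 (0.5 mol %), Cy3P·HBF4 (2 mol %), iPr2NEt (4 mol %), CH2Cl2, 0 °C
Reagents that add atoms: tributylstannane, CCCC[SnH](CCCC)CCCC
Why: Palladium-catalysed syn hydrostannylation of a terminal propargylic alcohol, in which the bulky phosphine should steer tin to the terminal carbon and so give the (E)-β-stannyl allylic alcohol.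

Step 10
Reactants: 10 (1S)-2-iodo-1-[(2Z)-oct-2-en-1-yl]cyclopent-2-en-1-ol; 16 methyl (5S,6E)-5-hydroxy-7-(tributylstannyl)hept-6-enoate
Product: 17 methyl (5S,6E)-5-hydroxy-7-{(5S)-5-hydroxy-5-[(2Z)-oct-2-en-1-yl]cyclopent-1-en-1-yl}hept-6-enoate
Conditions: Pd2(dba)3 (5 mol %), AsPh3 (20 mol %), CuI (10 mol %), DMF, rt to 40 °C
Reagents that add atoms: none
Why: Stille cross-coupling forms the C7–C8 bond with retention of both alkene geometries, AsPh3 and CuI speeding transmetalation at the hindered iodide and the neutral medium tolerating both free hydroxyls.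

Step 11
Reactants: 17 methyl (5S,6E)-5-hydroxy-7-{(5S)-5-hydroxy-5-[(2Z)-oct-2-en-1-yl]cyclopent-1-en-1-yl}hept-6-enoate
Product: 18 methyl (5S,6E)-5-acetoxy-7-{(5S)-5-hydroxy-5-[(2Z)-oct-2-en-1-yl]cyclopent-1-en-1-yl}hept-6-enoate
Conditions: Ac2O (1.1 equiv), pyridine, DMAP (5 mol %), CH2Cl2, 0 °C
Reagents that add atoms: acetic anhydride, CC(=O)OC(C)=O
Why: Selective O-acylation of the secondary C5 alcohol, since the hindered tertiary C12 hydroxyl, which must stay free for the next step, should not react at 0 °C with one equivalent of anhydride.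

Step 12
Reactants: 18 methyl (5S,6E)-5-acetoxy-7-{(5S)-5-hydroxy-5-[(2Z)-oct-2-en-1-yl]cyclopent-1-en-1-yl}hept-6-enoate
Product: 19 methyl (5S)-5-acetoxy-5-{(3S,5S,7aS)-5-hydroxy-5-[(2Z)-oct-2-en-1-yl]-3,5,6,7-tetrahydro-7aH-cyclopenta[c][1,2]dioxin-3-yl}pentanoate (5S,6S,9S,12S in prostanoid numbering)
Conditions: O2, 5,10,15,20-tetraphenylporphyrin (cat.), visible light, CH2Cl2, −30 °C
Reagents that add atoms: dioxygen, O=O
Why: Sensitised (singlet) oxygen adds to the s-cis C9=C8–C7=C6 diene in a concerted suprafacial [4+2] cycloaddition, forming the C9–O and C6–O bonds; the closest known reaction type is the photooxygenation of 1-vinylcycloalkenes to bicyclic 3,6-dihydro-1,2-dioxines. The six-membered dioxine ring is closed by the cycloaddition itself, both C–O bonds forming across the diene termini in one event, and the new C7=C8 double bond is necessarily cis within that ring, so that C6 and C9 lie on the same side (the later 7Z geometry). C9 is set by the face of attack, which the C12 stereocentre controls: the free tertiary hydroxyl can hydrogen-bond to the incoming oxygen in the non-polar medium and the octenyl CH2 on the same carbon shields the other face, so that oxygen should arrive syn to the hydroxyl. C6 is set by that same facial choice together with the E geometry of the C6=C7 alkene, since suprafacial delivery then places the C6 oxygen in the S configuration beside the preset C5 acetate. The step needs π-facial selectivity and chemoselectivity over ene oxygenation; the conjugated diene reaches the s-cis form easily (the s-trans form presses C6–H against the quaternary C12) and should react faster than the isolated cis C14=C15 alkene, and irradiation is stopped as soon as the diene is consumed.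

Step 13
Reactants: 19 endoperoxide (name as in step 12)
Product: 21 methyl (5S,6S,7Z)-5,6-diacetoxy-7-{(2S)-2-hydroxy-2-[(2Z)-oct-2-en-1-yl]-5-oxocyclopentylidene}heptanoate, via Z γ-hydroxy enone 20 (not isolated)
Conditions: Et3N (1.5 equiv), Ac2O (2 equiv), DMAP (0.1 equiv), CH2Cl2, 0 °C to rt
Reagents that add atoms: acetic anhydride, CC(=O)OC(C)=O
Why: Kornblum–DeLaMare rearrangement, in which the amine removes the C9 hydrogen as the O–O bond breaks to give the C9 ketone and the C6 alkoxide without touching the C7=C8 alkene or the C6 centre, and the C6 oxygen is acetylated as it forms so that hemiketal closure and furan formation are forestalled.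

Step 14
Reactants: 21 methyl (5S,6S,7Z)-5,6-diacetoxy-7-{(2S)-2-hydroxy-2-[(2Z)-oct-2-en-1-yl]-5-oxocyclopentylidene}heptanoate
Product: 23 methyl (5S,6S,7Z)-5,6-diacetoxy-7-{(2R)-4-chloro-2-[(2Z)-oct-2-en-1-yl]-5-oxo-2-(trimethylsilyloxy)cyclopentylidene}heptanoate (both C10 epimers), via bis-silyl dienol ether 22 (not isolated)
Conditions: TMSOTf (2.5 equiv), Et3N, CH2Cl2, −78 to 0 °C; volatiles removed, pentane filtration; NCS, THF, −78 to 0 °C
Reagents that add atoms: trimethylsilyl trifluoromethanesulfonate, C[Si](C)(C)OS(=O)(=O)C(F)(F)F; N-chlorosuccinimide, O=C1CCC(=O)N1Cl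
Why: Soft enolisation can only go towards C10 because C8 bears no hydrogen, and the resulting silyl enol ether (the C12 hydroxyl being silylated at the same time) is chlorinated at C10 by NCS in an electrophilic α-halogenation that should spare the isolated alkenes; the new C10 centre is removed in step 16.

Step 15
Reactants: 23 α-chloro ketone (name as in step 14)
Product: 25 methyl (5S,6S,7Z)-5,6-diacetoxy-7-{(2R)-4-chloro-2-[(2Z)-oct-2-en-1-yl]-5-oxo-4-(phenylselanyl)-2-(trimethylsilyloxy)cyclopentylidene}heptanoate (both C10 epimers), via chloro enol silane 24 (not isolated)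
Conditions: TMSOTf (1.2 equiv), Et3N, CH2Cl2, −78 to 0 °C; volatiles removed, pentane filtration; PhSeCl (1.05 equiv), THF, −78 °C
Reagents that add atoms: benzeneselenenyl chloride, Cl[Se]c1ccccc1
Why: A second enol silane forms at the chlorine-bearing C10 and is selenenylated there (α-selenenylation of a silyl enol ether), the electron-rich enol ether being expected to outrun the C14=C15 alkene for the selenenyl chloride at −78 °C.

Step 16
Reactants: 25 α-chloro α-phenylselanyl ketone (name as in step 15)
Product: 27 methyl (5S,6S,7Z)-5,6-diacetoxy-7-{(5R)-3-chloro-5-[(2Z)-oct-2-en-1-yl]-2-oxo-5-(trimethylsilyloxy)cyclopent-3-en-1-ylidene}heptanoate, via selenoxide 26 (not isolated)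
Conditions: H2O2 (30 % aq., 3 equiv), pyridine, CH2Cl2, 0 °C
Reagents that add atoms: none
Why: Selenoxide syn-elimination, in which oxidation at selenium is followed by elimination towards C11, the only carbon with a β-hydrogen, to give the C10-chloro C10=C11 enone, the excess peroxide turning the selenenic acid into the seleninic acid so that it cannot add to the alkenes.

Step 17
Reactants: 27 silyl-protected chlorodienone (name as in step 16)
Product: 28 methyl (5S,6S,7Z)-5,6-diacetoxy-7-{(5R)-3-chloro-5-hydroxy-5-[(2Z)-oct-2-en-1-yl]-2-oxocyclopent-3-en-1-ylidene}heptanoate (7Z-punaglandin 4)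
Conditions: HF·pyridine, pyridine, THF, 0 °C
Reagents that add atoms: none
Why: Fluoride-mediated cleavage of the tertiary trimethylsilyl ether under buffered conditions that should leave the two acetates, the methyl ester and the cross-conjugated chlorodienone untouched.

**Compound list**

1 | cyclopent-2-en-1-one | O=C1CCC=C1 | starting material
2 | 2-iodocyclopent-2-en-1-one | O=C1CCC=C1I | intermediate
3 | tetraallylstannane | C=CC[Sn](CC=C)(CC=C)CC=C | starting material
4 | (1S)-2-iodo-1-(prop-2-en-1-yl)cyclopent-2-en-1-ol | C=CC[C@@]1(O)CCC=C1I | intermediate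
5 | {[(1S)-2-iodo-1-(prop-2-en-1-yl)cyclopent-2-en-1-yl]oxy}trimethylsilane | C=CC[C@@]1(O[Si](C)(C)C)CCC=C1I | intermediate
6 | [(1S)-2-iodo-1-(trimethylsilyloxy)cyclopent-2-en-1-yl]acetaldehyde | O=CC[C@@]1(O[Si](C)(C)C)CCC=C1I | intermediate
7 | hexyltriphenylphosphonium bromide | CCCCCC[P+](c1ccccc1)(c1ccccc1)c1ccccc1.[Br-] | starting material
8 | hexylidenetriphenylphosphorane | CCCCCC=P(c1ccccc1)(c1ccccc1)c1ccccc1 | intermediate
9 | {[(1S)-2-iodo-1-[(2Z)-oct-2-en-1-yl]cyclopent-2-en-1-yl]oxy}trimethylsilane | CCCCC/C=C\C[C@@]1(O[Si](C)(C)C)CCC=C1I | intermediate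
10 | (1S)-2-iodo-1-[(2Z)-oct-2-en-1-yl]cyclopent-2-en-1-ol | CCCCC/C=C\C[C@@]1(O)CCC=C1I | intermediate
11 | methyl 5-chloro-5-oxopentanoate | COC(=O)CCCC(=O)Cl | starting material
12 | bis(trimethylsilyl)acetylene | C[Si](C)(C)C#C[Si](C)(C)C | starting material
13 | methyl 5-oxo-7-(trimethylsilyl)hept-6-ynoate | COC(=O)CCCC(=O)C#C[Si](C)(C)C | intermediate
14 | methyl (5S)-5-hydroxy-7-(trimethylsilyl)hept-6-ynoate | COC(=O)CCC[C@H](O)C#C[Si](C)(C)C | intermediate
15 | methyl (5S)-5-hydroxyhept-6-ynoate | COC(=O)CCC[C@H](O)C#C | intermediate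
16 | methyl (5S,6E)-5-hydroxy-7-(tributylstannyl)hept-6-enoate | COC(=O)CCC[C@H](O)/C=C/[Sn](CCCC)(CCCC)CCCC | intermediate
17 | methyl (5S,6E)-5-hydroxy-7-{(5S)-5-hydroxy-5-[(2Z)-oct-2-en-1-yl]cyclopent-1-en-1-yl}hept-6-enoate | CCCCC/C=C\C[C@@]1(O)CCC=C1/C=C/[C@H](CCCC(=O)OC)O | intermediate
18 | methyl (5S,6E)-5-acetoxy-7-{(5S)-5-hydroxy-5-[(2Z)-oct-2-en-1-yl]cyclopent-1-en-1-yl}hept-6-enoate | CCCCC/C=C\C[C@@]1(O)CCC=C1/C=C/[C@H](CCCC(=O)OC)OC(C)=O | intermediate
19 | methyl (5S)-5-acetoxy-5-{(3S,5S,7aS)-5-hydroxy-5-[(2Z)-oct-2-en-1-yl]-3,5,6,7-tetrahydro-7aH-cyclopenta[c][1,2]dioxin-3-yl}pentanoate | CCCCC/C=C\C[C@@]1(O)CC[C@@H]2OO[C@@H](C=C12)[C@H](CCCC(=O)OC)OC(C)=O | intermediate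
20 | methyl (5S,6S,7Z)-5-acetoxy-6-hydroxy-7-{(2S)-2-hydroxy-2-[(2Z)-oct-2-en-1-yl]-5-oxocyclopentylidene}heptanoate | CCCCC/C=C\C[C@@]1(O)CCC(=O)/C1=C\[C@H](O)[C@H](CCCC(=O)OC)OC(C)=O | intermediate
21 | methyl (5S,6S,7Z)-5,6-diacetoxy-7-{(2S)-2-hydroxy-2-[(2Z)-oct-2-en-1-yl]-5-oxocyclopentylidene}heptanoate | CCCCC/C=C\C[C@@]1(O)CCC(=O)/C1=C\[C@H](OC(C)=O)[C@H](CCCC(=O)OC)OC(C)=O | intermediate
22 | 9-O,12-O-bis(trimethylsilyl) C9=C10 dienol ether of 21 | CCCCC/C=C\C[C@@]1(O[Si](C)(C)C)CC=C(O[Si](C)(C)C)/C1=C\[C@H](OC(C)=O)[C@H](CCCC(=O)OC)OC(C)=O | intermediate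
23 | methyl (5S,6S,7Z)-5,6-diacetoxy-7-{(2R)-4-chloro-2-[(2Z)-oct-2-en-1-yl]-5-oxo-2-(trimethylsilyloxy)cyclopentylidene}heptanoate (both C10 epimers) | CCCCC/C=C\C[C@@]1(O[Si](C)(C)C)CC(Cl)C(=O)/C1=C\[C@H](OC(C)=O)[C@H](CCCC(=O)OC)OC(C)=O | intermediate
24 | 10-chloro 9-O-trimethylsilyl C9=C10 enol ether of 23 | CCCCC/C=C\C[C@@]1(O[Si](C)(C)C)CC(Cl)=C(O[Si](C)(C)C)/C1=C\[C@H](OC(C)=O)[C@H](CCCC(=O)OC)OC(C)=O | intermediate
25 | methyl (5S,6S,7Z)-5,6-diacetoxy-7-{(2R)-4-chloro-2-[(2Z)-oct-2-en-1-yl]-5-oxo-4-(phenylselanyl)-2-(trimethylsilyloxy)cyclopentylidene}heptanoate (both C10 epimers) | CCCCC/C=C\C[C@@]1(O[Si](C)(C)C)CC(Cl)([Se]c2ccccc2)C(=O)/C1=C\[C@H](OC(C)=O)[C@H](CCCC(=O)OC)OC(C)=O | intermediate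
26 | selenoxide of 25 | CCCCC/C=C\C[C@@]1(O[Si](C)(C)C)CC(Cl)([Se](=O)c2ccccc2)C(=O)/C1=C\[C@H](OC(C)=O)[C@H](CCCC(=O)OC)OC(C)=O | intermediate
27 | methyl (5S,6S,7Z)-5,6-diacetoxy-7-{(5R)-3-chloro-5-[(2Z)-oct-2-en-1-yl]-2-oxo-5-(trimethylsilyloxy)cyclopent-3-en-1-ylidene}heptanoate | CCCCC/C=C\C[C@@]1(O[Si](C)(C)C)C=C(Cl)C(=O)/C1=C\[C@H](OC(C)=O)[C@H](CCCC(=O)OC)OC(C)=O | intermediate
28 | 7Z-punaglandin 4, methyl (5S,6S,7Z)-5,6-diacetoxy-7-{(5R)-3-chloro-5-hydroxy-5-[(2Z)-oct-2-en-1-yl]-2-oxocyclopent-3-en-1-ylidene}heptanoate | CCCCC/C=C\C[C@@]1(O)C=C(Cl)C(=O)/C1=C\[C@H](OC(C)=O)[C@H](CCCC(=O)OC)OC(C)=O | target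

**Step count**

Total: 17 steps. Longest linear sequence: 13 steps (steps 1–5 and 10–17, from cyclopent-2-en-1-one); the stannane branch (steps 6–9) joins at step 10.

**Steps most likely to fail**

Step 12 (key step). Oxygen may arrive largely on the face anti to the C12 hydroxyl, which would give the wrong C6 configuration, or ene oxygenation at the C14=C15 alkene or at C10–H may compete with the cycloaddition. The fallback sets out from 18 and comes back at 21; it installs the 1,4-dioxygen pattern stepwise instead of by cycloaddition. Hydroxyl-directed epoxidation of 18 (VO(acac)2, tBuOOH, CH2Cl2, 0 °C) should deliver oxygen to the allylic C8=C9 alkene syn to the C12 hydroxyl and give the vinyl epoxide, the C8–C9 epoxide of 18 (8S,9S,12S) F1. Opening of F1 with AcOH under Pd(PPh3)4 catalysis (THF, 0 °C) ionises the C8–O bond with inversion and lets acetate attack the C6 end of the allyl complex anti to palladium. This net syn 1,4-addition should give the C9-hydroxy 5,6-diacetate with C6 cis to C9, methyl (5S,6S,7E)-5,6-diacetoxy-7-{(2S,5S)-2,5-dihydroxy-2-[(2Z)-oct-2-en-1-yl]cyclopentylidene}heptanoate F2. Oxidation of the C9 carbinol of F2 (Dess–Martin periodinane, NaHCO3, CH2Cl2) leads to 21, so that steps 12 and 13 are both bypassed.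

Step 13. The amine may remove the C6 hydrogen, which the C5 acetoxy group activates, instead of the C9 hydrogen and so give the C6 ketone; or the Z γ-hydroxy enone may close to its hemiketal and lose water to a furan before it is acetylated. The fallback sets out from 19 and comes back at 20 and so at 21. The O–O bond is reduced without base (thiourea, MeOH, 0 °C) to the ene-diol, methyl (5S,6S,7E)-5-acetoxy-6-hydroxy-7-{(2S,5S)-2,5-dihydroxy-2-[(2Z)-oct-2-en-1-yl]cyclopentylidene}heptanoate F3. The ring allylic C9 carbinol of F3 is then oxidised selectively with MnO2 (CH2Cl2, rt) to 20; the C6 carbinol is flanked by the electron-withdrawing C5 acetoxy group and is the more hindered one. Compound 20 is acetylated at once (Ac2O, pyridine, DMAP, 0 °C) to 21.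

Step 15. Selenenylation at the chlorine-bearing C10 builds a fully substituted centre and may be slow, so that the selenenyl chloride adds to the C14=C15 alkene instead. The fallback sets out from the enol silane 24 and comes back at 27. It is a Saegusa–Ito dehydrogenation: Pd(OAc)2 (1.1 equiv) in MeCN at rt should convert 24, through the palladium enolate and β-hydride elimination of a C11 hydrogen, directly into 27, so that 25 and 26 are bypassed. No new compound is made.

**Further compounds**

F1 | step 12 | methyl (5S,6E)-5-acetoxy-7-{(1S,2S,5S)-2-hydroxy-2-[(2Z)-oct-2-en-1-yl]-6-oxabicyclo[3.1.0]hexan-1-yl}hept-6-enoate (C8–C9 epoxide of 18, oxygen syn to the C12 hydroxyl) | CCCCC/C=C\C[C@@]1(O)CC[C@@H]2O[C@]12/C=C/[C@H](CCCC(=O)OC)OC(C)=O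
F2 | step 12 | methyl (5S,6S,7E)-5,6-diacetoxy-7-{(2S,5S)-2,5-dihydroxy-2-[(2Z)-oct-2-en-1-yl]cyclopentylidene}heptanoate (C6 cis to C9) | CCCCC/C=C\C[C@@]1(O)CC[C@H](O)/C1=C\[C@H](OC(C)=O)[C@H](CCCC(=O)OC)OC(C)=O
F3 | step 13 | methyl (5S,6S,7E)-5-acetoxy-6-hydroxy-7-{(2S,5S)-2,5-dihydroxy-2-[(2Z)-oct-2-en-1-yl]cyclopentylidene}heptanoate (C6 cis to C9) | CCCCC/C=C\C[C@@]1(O)CC[C@H](O)/C1=C\[C@H](O)[C@H](CCCC(=O)OC)OC(C)=O
F0 | step 15 | none | none
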